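**Plan**

- The target is a 1,3-diarylpropane. Ring A is a resorcinol carrying a 1,1-dimethylallyl group, ring B is the benzene ring of a 7-hydroxy-4-prenylbenzofuran (furan = ring C), and a CH2–CH2–CH2 chain runs from ring A to C5 of the benzofuran.
- The retrosynthesis cuts both C–C bonds at the central CH2 of that chain. Because this carbon lies between two benzylic CH2 groups, it can come from the methyl carbon of methyl phenyl sulfone, alkylated twice as a sulfonyl carbanion by two benzylic halides; the sulfonyl group is then removed reductively.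
- Ring-B bromide 12 (steps 1–8): ring C is closed on 6-bromovanillin by iodination and Sonogashira coupling–cyclisation, the methyl ether is exchanged for MOM, the prenyl group enters at C4 by Stille coupling, and CHO becomes CH2Br.
- Ring-A chloride 22 (steps 9–14): the 4-O-prenyl ether of 2,4-dihydroxybenzaldehyde undergoes an aromatic Claisen shift to C5 to set the 1,1-dimethylallyl group, and CHO becomes CH2Cl.
- The chain is joined in step 15 (ring A first, ring B second), followed by desulfonylation and MOM removal (steps 16–17).
- Stereochemistry: the target has no stereocentre and no configured alkene. The sulfone-bearing carbon of 25 is formed racemic and is erased in step 16.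

Key step: step 15

Remark: ring-B locants follow benzofuran numbering (O1, C2, C3, C3a, C4–C7, C7a); "prenyl" means 3-methylbut-2-en-1-yl.

**Route**

Step 1
Reactants: 1 2-bromo-4-hydroxy-5-methoxybenzaldehyde (6-bromovanillin)
Product: 2 2-bromo-4-hydroxy-3-iodo-5-methoxybenzaldehyde
Conditions: NIS, TFA (cat.), MeCN, 0 °C to rt
Reagents that add atoms: N-iodosuccinimide, O=C1CCC(=O)N1I
Why: Electrophilic aromatic iodination of a phenol, in which the free hydroxyl directs the iodine to its only open ortho position (C3, between OH and Br), the para position being blocked by the formyl group.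

Step 2
Reactants: 2 2-bromo-4-hydroxy-3-iodo-5-methoxybenzaldehyde; 3 ethynyltrimethylsilane
Product: 5 4-bromo-7-methoxy-2-(trimethylsilyl)-1-benzofuran-5-carbaldehyde, via alkynylphenol 4 (not isolated)
Conditions: Pd(PPh3)2Cl2 (cat.), CuI (cat.), Et3N, DMF, rt, then 60 °C; alkyne kept near one equivalent
Reagents that add atoms: none
Why: Sonogashira coupling should take place at the C–I bond at room temperature while the C–Br bond is kept for step 6, and on warming the acidic phenol of 4 adds 5-endo-dig to the metal-activated alkyne, the known tandem coupling–heteroannulation of ortho-iodophenols that closes ring C.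

Step 3
Reactants: 5 4-bromo-7-methoxy-2-(trimethylsilyl)-1-benzofuran-5-carbaldehyde
Product: 6 4-bromo-7-methoxy-1-benzofuran-5-carbaldehyde
Conditions: TBAF, THF, 0 °C to rt
Reagents that add atoms: none
Why: Fluoride-mediated protodesilylation of a 2-silylbenzofuran, whose C2–Si bond is readily cleaved; any uncyclised 4 carried over would be desilylated and cyclised by the same basic fluoride.

Step 4
Reactants: 6 4-bromo-7-methoxy-1-benzofuran-5-carbaldehyde
Product: 7 4-bromo-7-hydroxy-1-benzofuran-5-carbaldehyde
Conditions: BBr3, CH2Cl2, −78 to 0 °C; then H2O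
Reagents that add atoms: none
Why: Lewis-acid cleavage of an aryl methyl ether with BBr3, placed here because the prenyl and 1,1-dimethylallyl groups introduced later would not tolerate it, while the aldehyde, the aryl bromide and the electron-poor benzofuran should survive at low temperature.

Step 5
Reactants: 7 4-bromo-7-hydroxy-1-benzofuran-5-carbaldehyde
Product: 8 4-bromo-7-(methoxymethoxy)-1-benzofuran-5-carbaldehyde
Conditions: MOMCl, i-Pr2NEt, CH2Cl2, 0 °C to rt
Reagents that add atoms: chloromethyl methyl ether, COCCl
Why: Standard base-mediated MOM etherification of a phenol, giving an acetal that withstands the coupling, hydride and carbanion steps ahead and is removed by mild acid at the end.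

Step 6
Reactants: 8 4-bromo-7-(methoxymethoxy)-1-benzofuran-5-carbaldehyde; 9 tributyl(3-methylbut-2-en-1-yl)stannane
Product: 10 7-(methoxymethoxy)-4-(3-methylbut-2-en-1-yl)-1-benzofuran-5-carbaldehyde
Conditions: Pd(PPh3)4 (cat.), DMF, 100 °C
Reagents that add atoms: none
Why: Stille coupling, in which insertion of zerovalent palladium into the C–Br bond is assisted by the ortho formyl group and reductive elimination from the allylpalladium intermediate is expected at the less substituted terminus to give the linear prenyl group; aryl aldehydes are tolerated in this coupling.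

Step 7
Reactants: 10 7-(methoxymethoxy)-4-(3-methylbut-2-en-1-yl)-1-benzofuran-5-carbaldehyde
Product: 11 [7-(methoxymethoxy)-4-(3-methylbut-2-en-1-yl)-1-benzofuran-5-yl]methanol
Conditions: NaBH4, MeOH, 0 °C
Reagents that add atoms: none
Why: Chemoselective hydride reduction of an aryl aldehyde by NaBH4, which leaves the prenyl alkene, the benzofuran and the MOM ether untouched.

Step 8
Reactants: 11 [7-(methoxymethoxy)-4-(3-methylbut-2-en-1-yl)-1-benzofuran-5-yl]methanol
Product: 12 5-(bromomethyl)-7-(methoxymethoxy)-4-(3-methylbut-2-en-1-yl)-1-benzofuran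
Conditions: CBr4, PPh3, CH2Cl2, 0 °C
Reagents that add atoms: carbon tetrabromide, BrC(Br)(Br)Br
Why: Appel bromination converts the primary benzylic alcohol into the bromide by displacement of an alkoxyphosphonium ion under neutral conditions, without acid that would endanger the MOM ether or the prenyl alkene.

Step 9
Reactants: 13 2,4-dihydroxybenzaldehyde; 14 prenyl bromide (1-bromo-3-methylbut-2-ene)
Product: 15 2-hydroxy-4-[(3-methylbut-2-en-1-yl)oxy]benzaldehyde
Conditions: K2CO3, acetone, reflux
Reagents that add atoms: none
Why: Williamson etherification that is selective for the 4-hydroxyl, since the 2-hydroxyl is held in a hydrogen bond to the formyl group and is the less nucleophilic site.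

Step 10
Reactants: 15 2-hydroxy-4-[(3-methylbut-2-en-1-yl)oxy]benzaldehyde
Product: 16 2-(methoxymethoxy)-4-[(3-methylbut-2-en-1-yl)oxy]benzaldehyde
Conditions: MOMCl, i-Pr2NEt, CH2Cl2, 0 °C to reflux
Reagents that add atoms: chloromethyl methyl ether, COCCl
Why: MOM etherification of the chelated 2-hydroxyl, which protects it and, as a donor meta to the allyl ether oxygen, helps to steer the coming sigmatropic shift to C5.

Step 11
Reactants: 16 2-(methoxymethoxy)-4-[(3-methylbut-2-en-1-yl)oxy]benzaldehyde
Product: 18 4-hydroxy-2-(methoxymethoxy)-5-(2-methylbut-3-en-2-yl)benzaldehyde, via ortho-dienone 17 (not isolated)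
Conditions: PhNEt2, 190 °C, sealed tube, argon
Reagents that add atoms: none
Why: Aromatic Claisen rearrangement, in which the [3,3] shift of the aryl prenyl ether delivers the allyl unit with inversion, as a 1,1-dimethylallyl group, to the less hindered ortho position C5 (C3 lies between two oxygen substituents) and dienone 17 tautomerises to the phenol, while the basic amine solvent shields the MOM acetal and suppresses acid-induced cyclisation of the phenol onto the new vinyl group.

Step 12
Reactants: 18 4-hydroxy-2-(methoxymethoxy)-5-(2-methylbut-3-en-2-yl)benzaldehyde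
Product: 19 2,4-bis(methoxymethoxy)-5-(2-methylbut-3-en-2-yl)benzaldehyde
Conditions: MOMCl, i-Pr2NEt, CH2Cl2, 0 °C to rt
Reagents that add atoms: chloromethyl methyl ether, COCCl
Why: MOM etherification of the acidic para-formyl phenol, which removes the last acidic proton before the carbanion chemistry and blocks cyclisation onto the adjacent 1,1-dimethylallyl group.

Step 13
Reactants: 19 2,4-bis(methoxymethoxy)-5-(2-methylbut-3-en-2-yl)benzaldehyde
Product: 20 [2,4-bis(methoxymethoxy)-5-(2-methylbut-3-en-2-yl)phenyl]methanol
Conditions: NaBH4, MeOH, 0 °C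
Reagents that add atoms: none
Why: Chemoselective hydride reduction of the aryl aldehyde by NaBH4, with the vinyl group and the MOM ethers unaffected.

Step 14
Reactants: 20 [2,4-bis(methoxymethoxy)-5-(2-methylbut-3-en-2-yl)phenyl]methanol
Product: 22 1-(chloromethyl)-2,4-bis(methoxymethoxy)-5-(2-methylbut-3-en-2-yl)benzene, via benzylic mesylate 21 (not isolated)
Conditions: MsCl, Et3N, CH2Cl2, 0 °C to rt; crude chloride used at once in step 15
Reagents that add atoms: methanesulfonyl chloride, CS(=O)(=O)Cl
Why: Mesylation of the benzylic alcohol followed by in situ displacement of the mesylate by the chloride ion released, which is fast for an electron-rich 2,4-dialkoxybenzyl system, while the amine keeps the medium non-acidic for the MOM ethers.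

Step 15
Reactants: 23 methyl phenyl sulfone; 22 1-(chloromethyl)-2,4-bis(methoxymethoxy)-5-(2-methylbut-3-en-2-yl)benzene; 12 5-(bromomethyl)-7-(methoxymethoxy)-4-(3-methylbut-2-en-1-yl)-1-benzofuran
Product: 25 5-{3-[2,4-bis(methoxymethoxy)-5-(2-methylbut-3-en-2-yl)phenyl]-2-(phenylsulfonyl)propyl}-7-(methoxymethoxy)-4-(3-methylbut-2-en-1-yl)-1-benzofuran (racemic), via monoalkylated sulfone 24 (not isolated)
Conditions: 23, n-BuLi (1 equiv), THF, −78 °C; 22, −78 to −20 °C; n-BuLi (1 equiv), −78 °C; 12, DMPU, −78 to 0 °C; NH4Cl (aq.)
Reagents that add atoms: none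
Why: n-BuLi removes a methyl proton of 23 and the sulfonyl-stabilised carbanion displaces chloride from 22 in a bimolecular substitution to give 24; a second equivalent of n-BuLi, added only once 22 is consumed, deprotonates 24 at the sulfone-bearing CH2 and this carbanion displaces bromide from 12, so both C–C bonds of the central chain carbon form in one flask. The closest known reaction type is the sequential alkylation of alpha-sulfonyl carbanions, in which the sulfone acts as a methylene dianion equivalent ahead of reductive desulfonylation. No ring is closed. The sulfone-bearing carbon becomes the only stereocentre and is formed racemic with no controlling element, which is acceptable because step 16 removes it. The selectivity needed is mono- before dialkylation: the unalkylated methyl sulfone is the more acidic partner, so proton transfer should not pass the charge on to 24 while 22 is still present, and the one-to-one base stoichiometry in each stage keeps free n-BuLi away from the halides. Neither halide has a beta hydrogen, so elimination cannot compete, and the MOM ethers, the isolated alkenes and the benzofuran are inert to the carbanions at low temperature.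

Step 16
Reactants: 25 5-{3-[2,4-bis(methoxymethoxy)-5-(2-methylbut-3-en-2-yl)phenyl]-2-(phenylsulfonyl)propyl}-7-(methoxymethoxy)-4-(3-methylbut-2-en-1-yl)-1-benzofuran
Product: 26 5-{3-[2,4-bis(methoxymethoxy)-5-(2-methylbut-3-en-2-yl)phenyl]propyl}-7-(methoxymethoxy)-4-(3-methylbut-2-en-1-yl)-1-benzofuran
Conditions: Mg turnings, HgCl2 (cat.), MeOH/THF, rt to 50 °C
Reagents that add atoms: none
Why: Reductive desulfonylation by electron transfer from magnesium, in which the aryl sulfone radical anion fragments to benzenesulfinate and a secondary alkyl radical that is reduced further at the metal and protonated by methanol faster than it could add to the remote prenyl alkene; isolated alkenes, the benzofuran and MOM ethers are left intact and the only stereocentre disappears.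

Step 17
Reactants: 26 5-{3-[2,4-bis(methoxymethoxy)-5-(2-methylbut-3-en-2-yl)phenyl]propyl}-7-(methoxymethoxy)-4-(3-methylbut-2-en-1-yl)-1-benzofuran
Product: 27 4-{3-[7-hydroxy-4-(3-methylbut-2-en-1-yl)-1-benzofuran-5-yl]propyl}-6-(2-methylbut-3-en-2-yl)benzene-1,3-diol (CNP0288359.0)
Conditions: HCl (aq., cat.), MeOH, rt to 40 °C, dilute
Reagents that add atoms: none
Why: Acid-catalysed transacetalisation of the three MOM ethers to methanol (giving dimethoxymethane) frees the phenols under dilute, mild conditions that the prenyl alkene, which has no ortho hydroxyl to cyclise onto, and the monosubstituted vinyl group should tolerate.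

**Compound list**

1 | 2-bromo-4-hydroxy-5-methoxybenzaldehyde (6-bromovanillin) | COc1cc(C=O)c(Br)cc1O | starting material
2 | 2-bromo-4-hydroxy-3-iodo-5-methoxybenzaldehyde | COc1cc(C=O)c(Br)c(I)c1O | intermediate
3 | ethynyltrimethylsilane | C#C[Si](C)(C)C | starting material
4 | 2-bromo-4-hydroxy-5-methoxy-3-[(trimethylsilyl)ethynyl]benzaldehyde | COc1cc(C=O)c(Br)c(C#C[Si](C)(C)C)c1O | intermediate
5 | 4-bromo-7-methoxy-2-(trimethylsilyl)-1-benzofuran-5-carbaldehyde | COc1cc(C=O)c(Br)c2cc([Si](C)(C)C)oc12 | intermediate
6 | 4-bromo-7-methoxy-1-benzofuran-5-carbaldehyde | COc1cc(C=O)c(Br)c2ccoc12 | intermediate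
7 | 4-bromo-7-hydroxy-1-benzofuran-5-carbaldehyde | O=Cc1cc(O)c2occc2c1Br | intermediate
8 | 4-bromo-7-(methoxymethoxy)-1-benzofuran-5-carbaldehyde | COCOc1cc(C=O)c(Br)c2ccoc12 | intermediate
9 | tributyl(3-methylbut-2-en-1-yl)stannane | CC(C)=CC[Sn](CCCC)(CCCC)CCCC | starting material
10 | 7-(methoxymethoxy)-4-(3-methylbut-2-en-1-yl)-1-benzofuran-5-carbaldehyde | COCOc1cc(C=O)c(CC=C(C)C)c2ccoc12 | intermediate
11 | [7-(methoxymethoxy)-4-(3-methylbut-2-en-1-yl)-1-benzofuran-5-yl]methanol | COCOc1cc(CO)c(CC=C(C)C)c2ccoc12 | intermediate
12 | 5-(bromomethyl)-7-(methoxymethoxy)-4-(3-methylbut-2-en-1-yl)-1-benzofuran | CC(C)=CCc1c(CBr)cc(OCOC)c2occc12 | intermediate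
13 | 2,4-dihydroxybenzaldehyde | O=Cc1ccc(O)cc1O | starting material
14 | prenyl bromide (1-bromo-3-methylbut-2-ene) | CC(C)=CCBr | starting material
15 | 2-hydroxy-4-[(3-methylbut-2-en-1-yl)oxy]benzaldehyde | CC(C)=CCOc1ccc(C=O)c(O)c1 | intermediate
16 | 2-(methoxymethoxy)-4-[(3-methylbut-2-en-1-yl)oxy]benzaldehyde | CC(C)=CCOc1ccc(C=O)c(OCOC)c1 | intermediate
17 | 4-formyl-3-(methoxymethoxy)-6-(2-methylbut-3-en-2-yl)cyclohexa-2,4-dien-1-one (racemic) | O=CC1=CC(C(C)(C)C=C)C(=O)C=C1OCOC | intermediate
18 | 4-hydroxy-2-(methoxymethoxy)-5-(2-methylbut-3-en-2-yl)benzaldehyde | C=CC(C)(C)c1cc(C=O)c(OCOC)cc1O | intermediate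
19 | 2,4-bis(methoxymethoxy)-5-(2-methylbut-3-en-2-yl)benzaldehyde | C=CC(C)(C)c1cc(C=O)c(OCOC)cc1OCOC | intermediate
20 | [2,4-bis(methoxymethoxy)-5-(2-methylbut-3-en-2-yl)phenyl]methanol | C=CC(C)(C)c1cc(CO)c(OCOC)cc1OCOC | intermediate
21 | [2,4-bis(methoxymethoxy)-5-(2-methylbut-3-en-2-yl)phenyl]methyl methanesulfonate | C=CC(C)(C)c1cc(COS(C)(=O)=O)c(OCOC)cc1OCOC | intermediate
22 | 1-(chloromethyl)-2,4-bis(methoxymethoxy)-5-(2-methylbut-3-en-2-yl)benzene | C=CC(C)(C)c1cc(CCl)c(OCOC)cc1OCOC | intermediate
23 | methyl phenyl sulfone | CS(=O)(=O)c1ccccc1 | starting material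
24 | 1,5-bis(methoxymethoxy)-2-(2-methylbut-3-en-2-yl)-4-[2-(phenylsulfonyl)ethyl]benzene | C=CC(C)(C)c1cc(CCS(=O)(=O)c2ccccc2)c(OCOC)cc1OCOC | intermediate
25 | 5-{3-[2,4-bis(methoxymethoxy)-5-(2-methylbut-3-en-2-yl)phenyl]-2-(phenylsulfonyl)propyl}-7-(methoxymethoxy)-4-(3-methylbut-2-en-1-yl)-1-benzofuran (racemic) | C=CC(C)(C)c1cc(CC(Cc2cc(OCOC)c3occc3c2CC=C(C)C)S(=O)(=O)c2ccccc2)c(OCOC)cc1OCOC | intermediate
26 | 5-{3-[2,4-bis(methoxymethoxy)-5-(2-methylbut-3-en-2-yl)phenyl]propyl}-7-(methoxymethoxy)-4-(3-methylbut-2-en-1-yl)-1-benzofuran | C=CC(C)(C)c1cc(CCCc2cc(OCOC)c3occc3c2CC=C(C)C)c(OCOC)cc1OCOC | intermediate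
27 | 4-{3-[7-hydroxy-4-(3-methylbut-2-en-1-yl)-1-benzofuran-5-yl]propyl}-6-(2-methylbut-3-en-2-yl)benzene-1,3-diol (CNP0288359.0) | C=CC(C)(C)c1cc(CCCc2cc(O)c3occc3c2CC=C(C)C)c(O)cc1O | target

**Step count and risks**

Total step count: 17. Longest linear sequence: 11 steps (steps 1–8 and 15–17, from 1); the ring-A branch (steps 9–14) has 6 steps.

Steps most likely to fail:

1. Step 15. The risk is proton exchange between lithiated 23 and 24 while 22 is still present, which would lead to double alkylation by the same halide and leave 23 to be alkylated by 12; the labile chloride 22 may also ionise and self-condense before it is captured. The fallback sets out from 22 and 12 and replaces the linchpin by the far more acidic bis(phenylsulfonyl)methane, alkylated in two separate flasks. Deprotonation with NaH in DMF and alkylation with 22 should give 1-[2,2-bis(phenylsulfonyl)ethyl]-2,4-bis(methoxymethoxy)-5-(2-methylbut-3-en-2-yl)benzene F1, which is isolated. A second deprotonation with NaH and alkylation with 12 should give 5-{3-[2,4-bis(methoxymethoxy)-5-(2-methylbut-3-en-2-yl)phenyl]-2,2-bis(phenylsulfonyl)propyl}-7-(methoxymethoxy)-4-(3-methylbut-2-en-1-yl)-1-benzofuran F2. Mg in MeOH then removes both sulfonyl groups, and the route is rejoined at 26.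

2. Step 11. The risk is that the [3,3] shift is accompanied by loss of the prenyl group, by migration toward C3, or by further thermal reorganisation of the product (abnormal Claisen shift, cyclisation of the phenol onto the new vinyl group). The fallback sets out from 13 and installs the 1,1-dimethylallyl group by cross-coupling. Bromination (Br2, AcOH) should give 5-bromo-2,4-dihydroxybenzaldehyde F3. Double MOM etherification (MOMCl, i-Pr2NEt) gives 5-bromo-2,4-bis(methoxymethoxy)benzaldehyde F4. NaBH4 reduction, needed because an allylboron reagent would add to the aldehyde, gives [5-bromo-2,4-bis(methoxymethoxy)phenyl]methanol F5. A ligand-controlled gamma-selective Suzuki–Miyaura coupling with 3-methylbut-2-enylboronic acid pinacol ester (Pd(OAc)2, a branch-directing biarylphosphine, aqueous K3PO4, THF) then forms the quaternary benzylic carbon, and the route is rejoined at 20.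

3. Step 6. The risk is coupling through the more substituted allyl terminus to give the 1,1-dimethylallyl isomer, slow insertion into the flanked C4–Br bond, or addition of the allylstannane to the aldehyde. The fallback sets out from 8 and separates bond formation from the regiochemical question. Stille coupling with allyltributylstannane (Pd(PPh3)4, toluene, 100 °C) should give 4-allyl-7-(methoxymethoxy)-1-benzofuran-5-carbaldehyde F6. Cross-metathesis with excess 2-methylbut-2-ene (second-generation Grubbs catalyst, CH2Cl2, 40 °C) converts the allyl into the prenyl group, and the route is rejoined at 10.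

**Further compounds**

F1 | step 15 | 1-[2,2-bis(phenylsulfonyl)ethyl]-2,4-bis(methoxymethoxy)-5-(2-methylbut-3-en-2-yl)benzene | C=CC(C)(C)c1cc(CC(S(=O)(=O)c2ccccc2)S(=O)(=O)c2ccccc2)c(OCOC)cc1OCOC
F2 | step 15 | 5-{3-[2,4-bis(methoxymethoxy)-5-(2-methylbut-3-en-2-yl)phenyl]-2,2-bis(phenylsulfonyl)propyl}-7-(methoxymethoxy)-4-(3-methylbut-2-en-1-yl)-1-benzofuran | C=CC(C)(C)c1cc(CC(Cc2cc(OCOC)c3occc3c2CC=C(C)C)(S(=O)(=O)c2ccccc2)S(=O)(=O)c2ccccc2)c(OCOC)cc1OCOC
F3 | step 11 | 5-bromo-2,4-dihydroxybenzaldehyde | O=Cc1cc(Br)c(O)cc1O
F4 | step 11 | 5-bromo-2,4-bis(methoxymethoxy)benzaldehyde | COCOc1cc(OCOC)c(C=O)cc1Br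
F5 | step 11 | [5-bromo-2,4-bis(methoxymethoxy)phenyl]methanol | COCOc1cc(OCOC)c(CO)cc1Br
F6 | step 6 | 4-allyl-7-(methoxymethoxy)-1-benzofuran-5-carbaldehyde | COCOc1cc(C=O)c(CC=C)c2ccoc12
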